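**Plan**
- Retrosynthesis: the C40 polyene is cut at C11=C12 and C11'=C12' (two Wittig reactions on the C10 dialdehyde), each C15 end piece at C7=C8 (Horner–Wadsworth–Emmons), and the ring at C5–C6, the bond made by Ireland–Claisen ring contraction of a 6-propenyl δ-lactone.
- Enabling feature: C6 lies between quaternary C1 and C5; C7 on C6 and the C18 methyl on C5 correspond to the carboxyl carbon and the alkene terminus of a lactone-enolate Claisen product, and the C3=C4 alkene left behind is where the C4 oxygen enters.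
- Forward: the lactone ring is built first from 3,3-dimethylglutaric anhydride and an (E)-propenyl unit, then contracted to the carbocycle; iodolactonisation brings in the C4 oxygen; the chain is extended to a C15 dienoate and turned into one C15 phosphonium salt.
- That salt is used twice on the C10 dialdehyde: first coupling, oxidation of C4' to the ketone (ring 2), second coupling (ring 1).
- Stereochemistry: CBS reduction sets the carbinol centre, the [3,3] step transfers it to C6, C5 is equilibrated to trans next to the C4 ketone, C4 comes from axial hydride addition, and the chain geometry from HWE/Wittig with thermal equilibration to all-E.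

Key step: step 6

Remark: carotenoid numbering is used (ring 1 = hydroxy ring, primed atoms = keto ring 2); Z isomers formed at the new C11=C12 and C11'=C12' bonds are assumed to equilibrate to E on heating, as is usual at this position.

**Step 1**
Reactants: 1 3,3-dimethylglutaric anhydride
Product: 2 5-methoxy-3,3-dimethyl-5-oxopentanoic acid
Conditions: MeOH, 4-(dimethylamino)pyridine (cat.), 65 °C
Reagents that add atoms: methanol, SMILES CO
Why: Methanolysis (nucleophilic acyl substitution) of the symmetrical cyclic anhydride can give only one half ester, so the two carboxyl ends are told apart without a selectivity problem.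

**Step 2**
Reactants: 2 5-methoxy-3,3-dimethyl-5-oxopentanoic acid
Product: 3 methyl 5-chloro-3,3-dimethyl-5-oxopentanoate
Conditions: (COCl)2, DMF (cat.), CH2Cl2, 0 °C to rt; concentrate
Reagents that add atoms: oxalyl chloride, SMILES ClC(=O)C(=O)Cl
Why: Acid chloride formation under DMF (Vilsmeier-type) catalysis activates the free acid while the methyl ester stays untouched.

**Step 3**
Reactants: 3 methyl 5-chloro-3,3-dimethyl-5-oxopentanoate; 4 (E)-1-bromoprop-1-ene
Product: 7 methyl (E)-3,3-dimethyl-5-oxooct-6-enoate, via (E)-prop-1-enyllithium 5 (not isolated), via (E)-prop-1-enylzinc chloride 6 (not isolated)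
Conditions: 4, (CH3)3CLi (2 equiv), Et2O, −78 °C; ZnCl2, THF, −78 to 0 °C; then 3, Pd(PPh3)4 (cat.), THF, 0 °C to rt
Reagents that add atoms: none
Why: Bromine–lithium exchange keeps the E geometry, transmetalation to zinc tempers the nucleophile, and the Pd-catalysed Negishi acylation couples only at the acid chloride, so the (E)-enone should form without attack on the ester or the product ketone.

**Step 4**
Reactants: 7 methyl (E)-3,3-dimethyl-5-oxooct-6-enoate
Product: 8 methyl (5S,6E)-5-hydroxy-3,3-dimethyloct-6-enoate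
Conditions: (R)-1-methyl-3,3-diphenyltetrahydro-1H,3H-pyrrolo[1,2-c][1,3,2]oxazaborole (0.15 equiv), catecholborane, toluene, −78 °C
Reagents that add atoms: none
Why: Corey–Bakshi–Shibata reduction: with the propenyl group acting as the larger ketone substituent, the (R)-configured catalyst should deliver hydride to the face that gives the (S)-allylic alcohol, and catecholborane at −78 °C leaves the alkene and ester alone.

**Step 5**
Reactants: 8 methyl (5S,6E)-5-hydroxy-3,3-dimethyloct-6-enoate
Product: 9 (6S)-4,4-dimethyl-6-[(1E)-prop-1-en-1-yl]oxan-2-one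
Conditions: pyridinium p-toluenesulfonate (cat.), toluene, 60 °C, MeOH removed
Reagents that add atoms: none
Why: Acid-catalysed lactonisation (intramolecular transesterification) is helped by the gem-dimethyl (Thorpe–Ingold) effect and takes place at the ester carbonyl, so the carbinol C–O bond and its configuration are not touched.

**Step 6**
Reactants: 9 (6S)-4,4-dimethyl-6-[(1E)-prop-1-en-1-yl]oxan-2-one
Product: 12 (1S,2S)-2,6,6-trimethylcyclohex-3-ene-1-carboxylic acid, via silyl ketene acetal 10 (not isolated), via trimethylsilyl ester 11 (not isolated)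
Conditions: LiN(iPr)2, Me3SiCl (present from the start), THF, −78 °C; then toluene, 110 °C; then 1 M HCl, THF, rt
Reagents that add atoms: none
Why: LiN(iPr)2 removes a proton from the only enolisable position (lactone C3) and Me3SiCl traps the enolate on oxygen as cyclic silyl ketene acetal 10; on heating, its C=C(OSi)–O–CH–CH=CH array undergoes an Ireland–Claisen [3,3] sigmatropic rearrangement in which the ketene-acetal carbon bonds to the propenyl terminus (the C5–C6 bond) as the ring C–O bond breaks, and acid hydrolysis of silyl ester 11 frees the acid. The closest known reaction type is the ring contraction of 6-alkenyl δ-lactone silyl ketene acetals to cyclohex-3-enecarboxylic acids. The six-membered carbocycle closes by this pericyclic ring contraction: the C4(Me)2–CH2 tether joins the ketene-acetal carbon and the carbinol carbon, which are 1,4-related in the six-atom array, so only a boat-like, bicyclo[2.2.2]octane-shaped transition state is possible. C6 (C1 of the acid) is set by suprafacial transfer of chirality from the (S)-carbinol centre through this rigid boat and should be S. C5 (C2 of the acid) is set by the E geometry of the propenyl group, whose methyl points away from the tether and therefore ends up cis to the carboxyl. The step needs O-silylation without lactone self-condensation, which the internal quench at −78 °C secures, and a single transition-state geometry, which the tether secures because a chair cannot be reached.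

**Step 7**
Reactants: 12 (1S,2S)-2,6,6-trimethylcyclohex-3-ene-1-carboxylic acid
Product: 13 (1S,4R,5R,8R)-4-iodo-2,2,8-trimethyl-6-oxabicyclo[3.2.1]octan-7-one
Conditions: I2, NaHCO3, H2O–CH2Cl2, 0 °C to rt, dark
Reagents that add atoms: iodine, SMILES II
Why: Iodolactonisation: the carboxylate opens the iodonium ion of the C3=C4 alkene anti and in the five-membered (γ-lactone) mode, so oxygen enters C4 on the face of C7 and iodine C3 on the other face, with the C5 methyl equatorial on the one-carbon bridge.

**Step 8**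
Reactants: 13 (1S,4R,5R,8R)-4-iodo-2,2,8-trimethyl-6-oxabicyclo[3.2.1]octan-7-one
Product: 14 (1S,5S,8R)-2,2,8-trimethyl-6-oxabicyclo[3.2.1]octan-7-one
Conditions: Bu3SnH, 2,2'-azobis(2-methylpropionitrile) (cat.), toluene, 80 °C
Reagents that add atoms: none
Why: Radical chain dehalogenation with tin hydride removes the secondary iodide without touching the lactone or any stereocentre that is kept.

**Step 9**
Reactants: 14 (1S,5S,8R)-2,2,8-trimethyl-6-oxabicyclo[3.2.1]octan-7-one
Product: 15 (1S,5S,8R)-2,2,8-trimethyl-6-oxabicyclo[3.2.1]octan-7-ol (both C7 epimers)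
Conditions: iBu2AlH (1.1 equiv), CH2Cl2, −78 °C; aqueous potassium sodium tartrate
Reagents that add atoms: none
Why: Half-reduction of a lactone: iBu2AlH adds once at −78 °C and the tetrahedral aluminium alkoxide survives until work-up, so reduction should stop at the bicyclic lactol.

**Step 10**
Reactants: 15 (1S,5S,8R)-2,2,8-trimethyl-6-oxabicyclo[3.2.1]octan-7-ol; 16 triethyl (E)-3-methyl-4-phosphonobut-2-enoate
Product: 18 ethyl (2E,4E)-5-[(1S,2R,3S)-3-hydroxy-2,6,6-trimethylcyclohexyl]-3-methylpenta-2,4-dienoate, via hydroxy aldehyde 17 (not isolated)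
Conditions: 16 (2.5 equiv), LiN(SiMe3)2 (2.4 equiv), THF, −78 to 0 °C; then 15, 0 °C to rt
Reagents that add atoms: none
Why: Horner–Wadsworth–Emmons olefination: the lactol is in equilibrium with hydroxy aldehyde 17, which the lithiated phosphonate (in excess, part of it deprotonating the hydroxyl) should convert into the (E)-C7=C8 alkene, while the C9=C10 geometry comes from the (E)-reagent.

**Step 11**
Reactants: 18 ethyl (2E,4E)-5-[(1S,2R,3S)-3-hydroxy-2,6,6-trimethylcyclohexyl]-3-methylpenta-2,4-dienoate
Product: 19 ethyl (2E,4E)-3-methyl-5-[(1S,2R)-2,6,6-trimethyl-3-oxocyclohexyl]penta-2,4-dienoate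
Conditions: Dess–Martin periodinane (1,1,1-triacetoxy-1,1-dihydro-1,2-benziodoxol-3(1H)-one), NaHCO3, CH2Cl2, 0 °C to rt
Reagents that add atoms: none
Why: Dess–Martin oxidation turns the only hydroxyl into the C4 ketone under buffered conditions that tolerate the dienoate.

**Step 12**
Reactants: 19 ethyl (2E,4E)-3-methyl-5-[(1S,2R)-2,6,6-trimethyl-3-oxocyclohexyl]penta-2,4-dienoate
Product: 20 ethyl (2E,4E)-3-methyl-5-[(1S,2S)-2,6,6-trimethyl-3-oxocyclohexyl]penta-2,4-dienoate
Conditions: DBU (0.5 equiv), toluene, 50 °C; trans isomer separated, cis fraction resubmitted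
Reagents that add atoms: none
Why: Base-mediated epimerisation through the enolate: C5 is the only stereocentre α to the ketone, and equilibration should favour the trans isomer with C5 methyl and C6 chain both equatorial, since the cis isomer must place the C6 chain axial or bring the C5 methyl syn-axial to a C1 methyl; C6 is not acidic here and keeps its configuration.

**Step 13**
Reactants: 20 ethyl (2E,4E)-3-methyl-5-[(1S,2S)-2,6,6-trimethyl-3-oxocyclohexyl]penta-2,4-dienoate
Product: 21 ethyl (2E,4E)-5-[(1S,2S,3S)-3-hydroxy-2,6,6-trimethylcyclohexyl]-3-methylpenta-2,4-dienoate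
Conditions: NaBH4, CeCl3·7H2O, MeOH, −78 °C
Reagents that add atoms: none
Why: Luche reduction: the small hydride should attack the chair with equatorial C5 and C6 substituents along the axial trajectory, which no axial group blocks, giving the equatorial (4S) alcohol trans to the C5 methyl and cis to the chain, with the dienoate untouched.

**Step 14**
Reactants: 21 ethyl (2E,4E)-5-[(1S,2S,3S)-3-hydroxy-2,6,6-trimethylcyclohexyl]-3-methylpenta-2,4-dienoate
Product: 22 (1S,2S,3S)-3-[(1E,3E)-5-hydroxy-3-methylpenta-1,3-dien-1-yl]-2,4,4-trimethylcyclohexan-1-ol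
Conditions: iBu2AlH (3.5 equiv), CH2Cl2, −78 °C; aqueous potassium sodium tartrate
Reagents that add atoms: none
Why: iBu2AlH reduces the conjugated ester in 1,2-fashion to the allylic alcohol without affecting the diene or the stereocentres.

**Step 15**
Reactants: 22 (1S,2S,3S)-3-[(1E,3E)-5-hydroxy-3-methylpenta-1,3-dien-1-yl]-2,4,4-trimethylcyclohexan-1-ol
Product: 23 [(2E,4E)-5-[(1S,2S,3S)-3-hydroxy-2,6,6-trimethylcyclohexyl]-3-methylpenta-2,4-dien-1-yl]triphenylphosphonium bromide
Conditions: PPh3·HBr, MeOH, rt; precipitation from ethyl acetate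
Reagents that add atoms: triphenylphosphine hydrobromide, SMILES Br.c1ccc(cc1)P(c1ccccc1)c1ccccc1
Why: Triphenylphosphine hydrobromide ionises the primary dienylic alcohol to a pentadienyl cation that the phosphine captures at the unhindered terminus (the usual way to C15 Wittig salts), which should give the (2E,4E) salt under thermodynamic control while the non-allylic secondary hydroxyl does not react.

**Step 16**
Reactants: 23 the C15 phosphonium bromide; 24 (2E,4E,6E)-2,7-dimethylocta-2,4,6-trienedial
Product: 25 (2E,4E,6E,8E,10E,12E)-13-[(1S,2S,3S)-3-hydroxy-2,6,6-trimethylcyclohexyl]-2,7,11-trimethyltrideca-2,4,6,8,10,12-hexaenal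
Conditions: 24 (4 equiv), 1,2-epoxybutane, EtOH, 75 °C, N2, dark; excess 24 recovered
Reagents that add atoms: none
Why: Wittig olefination in which 1,2-epoxybutane takes up HBr and generates the ylide under nearly neutral conditions; a several-fold excess of the symmetrical dialdehyde should direct the reaction to mono-olefination, and the free hydroxyl is tolerated.

**Step 17**
Reactants: 25 the C25 hydroxy aldehyde
Product: 26 (2E,4E,6E,8E,10E,12E)-2,7,11-trimethyl-13-[(1S,2S)-2,6,6-trimethyl-3-oxocyclohexyl]trideca-2,4,6,8,10,12-hexaenal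
Conditions: Dess–Martin periodinane, NaHCO3, CH2Cl2, 0 °C, dark
Reagents that add atoms: none
Why: Dess–Martin oxidation of the single secondary hydroxyl under buffered conditions at low temperature should leave aldehyde and hexaene untouched and give the ketone whose C5' centre already has the stable trans arrangement.

**Step 18**
Reactants: 26 the C25 keto aldehyde; 23 the C15 phosphonium bromide
Product: 27 (4S,5S,6S,5'S,6'S)-4-hydroxy-5,6,5',6'-tetrahydro-β,β-caroten-4'-one (all-E), CNP0107241.1
Conditions: 23 (1.3 equiv), 1,2-epoxybutane, EtOH, 75 °C, N2, dark; then heptane, reflux; crystallisation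
Reagents that add atoms: none
Why: Second Wittig olefination under the same nearly neutral conditions, which spare the epimerisable C5' centre; the semi-stabilised ylide should react with the aldehyde and not with the hindered ring ketone, and heating equilibrates Z isomers of the new C11=C12 bond to the all-E polyene.

**Compound list**
1 | 3,3-dimethylglutaric anhydride | CC1(C)CC(=O)OC(=O)C1 | starting material
2 | 5-methoxy-3,3-dimethyl-5-oxopentanoic acid | COC(=O)CC(C)(C)CC(=O)O | intermediate
3 | methyl 5-chloro-3,3-dimethyl-5-oxopentanoate | COC(=O)CC(C)(C)CC(=O)Cl | intermediate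
4 | (E)-1-bromoprop-1-ene | C/C=C/Br | starting material
5 | (E)-prop-1-enyllithium | C/C=C/[Li] | intermediate
6 | (E)-prop-1-enylzinc chloride | C/C=C/[Zn]Cl | intermediate
7 | methyl (E)-3,3-dimethyl-5-oxooct-6-enoate | COC(=O)CC(C)(C)CC(=O)/C=C/C | intermediate
8 | methyl (5S,6E)-5-hydroxy-3,3-dimethyloct-6-enoate | C/C=C/[C@@H](O)CC(C)(C)CC(=O)OC | intermediate
9 | (6S)-4,4-dimethyl-6-[(1E)-prop-1-en-1-yl]oxan-2-one | C/C=C/[C@@H]1CC(C)(C)CC(=O)O1 | intermediate
10 | trimethyl({(2S)-4,4-dimethyl-2-[(1E)-prop-1-en-1-yl]-3,4-dihydro-2H-pyran-6-yl}oxy)silane | C/C=C/[C@@H]1CC(C)(C)C=C(O[Si](C)(C)C)O1 | intermediate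
11 | trimethylsilyl (1S,2S)-2,6,6-trimethylcyclohex-3-ene-1-carboxylate | C[Si](C)(C)OC(=O)[C@H]1[C@@H](C)C=CCC1(C)C | intermediate
12 | (1S,2S)-2,6,6-trimethylcyclohex-3-ene-1-carboxylic acid | OC(=O)[C@H]1[C@@H](C)C=CCC1(C)C | intermediate
13 | (1S,4R,5R,8R)-4-iodo-2,2,8-trimethyl-6-oxabicyclo[3.2.1]octan-7-one | C[C@@H]1[C@@H]2C(=O)O[C@H]1[C@H](I)CC2(C)C | intermediate
14 | (1S,5S,8R)-2,2,8-trimethyl-6-oxabicyclo[3.2.1]octan-7-one | C[C@@H]1[C@@H]2C(=O)O[C@H]1CCC2(C)C | intermediate
15 | (1S,5S,8R)-2,2,8-trimethyl-6-oxabicyclo[3.2.1]octan-7-ol (both C7 epimers) | C[C@@H]1[C@@H]2C(O)O[C@H]1CCC2(C)C | intermediate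
16 | triethyl (E)-3-methyl-4-phosphonobut-2-enoate | CCOC(=O)/C=C(\C)CP(=O)(OCC)OCC | starting material
17 | (1S,2R,3S)-3-hydroxy-2,6,6-trimethylcyclohexane-1-carbaldehyde | O=C[C@H]1[C@@H](C)[C@@H](O)CCC1(C)C | intermediate
18 | ethyl (2E,4E)-5-[(1S,2R,3S)-3-hydroxy-2,6,6-trimethylcyclohexyl]-3-methylpenta-2,4-dienoate | CCOC(=O)/C=C(C)/C=C/[C@H]1[C@@H](C)[C@@H](O)CCC1(C)C | intermediate
19 | ethyl (2E,4E)-3-methyl-5-[(1S,2R)-2,6,6-trimethyl-3-oxocyclohexyl]penta-2,4-dienoate | CCOC(=O)/C=C(C)/C=C/[C@H]1[C@@H](C)C(=O)CCC1(C)C | intermediate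
20 | ethyl (2E,4E)-3-methyl-5-[(1S,2S)-2,6,6-trimethyl-3-oxocyclohexyl]penta-2,4-dienoate | CCOC(=O)/C=C(C)/C=C/[C@H]1[C@H](C)C(=O)CCC1(C)C | intermediate
21 | ethyl (2E,4E)-5-[(1S,2S,3S)-3-hydroxy-2,6,6-trimethylcyclohexyl]-3-methylpenta-2,4-dienoate | CCOC(=O)/C=C(C)/C=C/[C@H]1[C@H](C)[C@@H](O)CCC1(C)C | intermediate
22 | (1S,2S,3S)-3-[(1E,3E)-5-hydroxy-3-methylpenta-1,3-dien-1-yl]-2,4,4-trimethylcyclohexan-1-ol | OC/C=C(C)/C=C/[C@H]1[C@H](C)[C@@H](O)CCC1(C)C | intermediate
23 | [(2E,4E)-5-[(1S,2S,3S)-3-hydroxy-2,6,6-trimethylcyclohexyl]-3-methylpenta-2,4-dien-1-yl]triphenylphosphonium bromide | [Br-].C(/C=C(C)/C=C/[C@H]1[C@H](C)[C@@H](O)CCC1(C)C)[P+](c1ccccc1)(c1ccccc1)c1ccccc1 | intermediate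
24 | (2E,4E,6E)-2,7-dimethylocta-2,4,6-trienedial | O=C/C(C)=C/C=C/C=C(C)/C=O | starting material
25 | (2E,4E,6E,8E,10E,12E)-13-[(1S,2S,3S)-3-hydroxy-2,6,6-trimethylcyclohexyl]-2,7,11-trimethyltrideca-2,4,6,8,10,12-hexaenal | O=C/C(C)=C/C=C/C=C(C)/C=C/C=C(C)/C=C/[C@H]1[C@H](C)[C@@H](O)CCC1(C)C | intermediate
26 | (2E,4E,6E,8E,10E,12E)-2,7,11-trimethyl-13-[(1S,2S)-2,6,6-trimethyl-3-oxocyclohexyl]trideca-2,4,6,8,10,12-hexaenal | O=C/C(C)=C/C=C/C=C(C)/C=C/C=C(C)/C=C/[C@H]1[C@H](C)C(=O)CCC1(C)C | intermediate
27 | (4S,5S,6S,5'S,6'S)-4-hydroxy-5,6,5',6'-tetrahydro-β,β-caroten-4'-one (all-E) | CC(/C=C/C=C(C)/C=C/[C@H]1[C@H](C)[C@@H](O)CCC1(C)C)=C\C=C\C=C(C)\C=C\C=C(C)\C=C\[C@H]1[C@H](C)C(=O)CCC1(C)C | target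

**Step count**
Total step count: 18. Longest linear sequence: 18 steps (1 to 27; salt 23 enters in steps 16 and 18).

**Steps most likely to fail**

Step 10. Ring opening of the bridged lactol to its hindered aldehyde form may be too slow for olefination, the aldehyde may epimerise at C6 under the basic conditions, and the C4 alkoxide of the product may add back to the dienoate (intramolecular 1,6-oxa-Michael addition). The fallback sets out from 14 and comes back at 21: the ring is given its final configuration before the chain is attached, so that olefination is done on an aldehyde that neither lactolises nor cyclises readily. Lactone 14 is opened with MeNH(OMe)·HCl and AlMe3 (CH2Cl2, 0 °C) to the Weinreb amide (1S,2R,3S)-3-hydroxy-N-methoxy-N,2,6,6-tetramethylcyclohexane-1-carboxamide F1. Dess–Martin oxidation gives the cis keto amide (1S,2R)-N-methoxy-N,2,6,6-tetramethyl-3-oxocyclohexane-1-carboxamide F2. DBU equilibrates it to the trans keto amide (1S,2S)-N-methoxy-N,2,6,6-tetramethyl-3-oxocyclohexane-1-carboxamide F3; the amide α-position is not acidic enough to be touched. NaBH4 with CeCl3·7H2O gives the equatorial alcohol (1S,2S,3S)-3-hydroxy-N-methoxy-N,2,6,6-tetramethylcyclohexane-1-carboxamide F4. LiAlH4 (THF, −78 °C) reduces the Weinreb amide to (1S,2S,3S)-3-hydroxy-2,6,6-trimethylcyclohexane-1-carbaldehyde F5, whose formyl and hydroxyl groups are both equatorial, so that ring closure would need the flipped chair with a syn-axial methyl pair. Horner–Wadsworth–Emmons olefination of this aldehyde with 16 and LiN(SiMe3)2 gives 21 directly, and steps 11 to 13 are not needed.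

Step 12. The equilibrium at C5 may not lie far enough on the trans side, so that conversion stays incomplete however long the base acts. The fallback sets out from 7 and comes back at 20: the correction is moved from C5 to C6 in the mirror-image series, where C6 is α to an ester, its inversion relieves a 1,3-diaxial arrangement and the inverted product cannot close back to the lactone. Reduction of 7 with the (S)-configured oxazaborolidine and catecholborane gives methyl (5R,6E)-5-hydroxy-3,3-dimethyloct-6-enoate F6, which is lactonised to (6R)-4,4-dimethyl-6-[(1E)-prop-1-en-1-yl]oxan-2-one F7. The same ring contraction (LiN(iPr)2, Me3SiCl; heat; HCl) leads through trimethyl({(2R)-4,4-dimethyl-2-[(1E)-prop-1-en-1-yl]-3,4-dihydro-2H-pyran-6-yl}oxy)silane F8 and trimethylsilyl (1R,2R)-2,6,6-trimethylcyclohex-3-ene-1-carboxylate F9 to (1R,2R)-2,6,6-trimethylcyclohex-3-ene-1-carboxylic acid F10. In this acid C5 already has the spatial arrangement of the target and C6 the opposite one. Iodolactonisation gives (1R,4S,5S,8S)-4-iodo-2,2,8-trimethyl-6-oxabicyclo[3.2.1]octan-7-one F11, and Bu3SnH gives (1R,5R,8S)-2,2,8-trimethyl-6-oxabicyclo[3.2.1]octan-7-one F12. NaOMe in MeOH at reflux opens the lactone to methyl (1R,2S,3R)-3-hydroxy-2,6,6-trimethylcyclohexane-1-carboxylate F13, which is not isolated. It epimerises at the ester α-carbon to methyl (1S,2S,3R)-3-hydroxy-2,6,6-trimethylcyclohexane-1-carboxylate F14, with ester and C5 methyl equatorial and the hydroxyl trans to the ester. iBu2AlH (CH2Cl2, −78 °C) gives (1S,2S,3R)-3-hydroxy-2,6,6-trimethylcyclohexane-1-carbaldehyde F15. Olefination with 16 gives ethyl (2E,4E)-5-[(1S,2S,3R)-3-hydroxy-2,6,6-trimethylcyclohexyl]-3-methylpenta-2,4-dienoate F16, and Dess–Martin oxidation gives 20.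

Step 13. Facial selectivity of hydride addition may be poor (competing equatorial attack), giving both C4 epimers. The fallback sets out from 20 and comes back at 21: the selectivity is turned the other way on purpose and the centre is then inverted. Li[(sec-Bu)3BH] (THF, −78 °C) adds from the equatorial side and should give the axial alcohol ethyl (2E,4E)-5-[(1S,2S,3R)-3-hydroxy-2,6,6-trimethylcyclohexyl]-3-methylpenta-2,4-dienoate F16, the same compound as in the fallback to step 12. Mitsunobu reaction with 4-nitrobenzoic acid, PPh3 and diisopropyl azodicarboxylate inverts C4 to ethyl (2E,4E)-3-methyl-5-[(1S,2S,3S)-2,6,6-trimethyl-3-(4-nitrobenzoyloxy)cyclohexyl]penta-2,4-dienoate F17, and K2CO3 in EtOH removes the 4-nitrobenzoate to give 21.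

**Further compounds**
F1 | step 10 | (1S,2R,3S)-3-hydroxy-N-methoxy-N,2,6,6-tetramethylcyclohexane-1-carboxamide | CON(C)C(=O)[C@H]1[C@@H](C)[C@@H](O)CCC1(C)C
F2 | step 10 | (1S,2R)-N-methoxy-N,2,6,6-tetramethyl-3-oxocyclohexane-1-carboxamide | CON(C)C(=O)[C@H]1[C@@H](C)C(=O)CCC1(C)C
F3 | step 10 | (1S,2S)-N-methoxy-N,2,6,6-tetramethyl-3-oxocyclohexane-1-carboxamide | CON(C)C(=O)[C@H]1[C@H](C)C(=O)CCC1(C)C
F4 | step 10 | (1S,2S,3S)-3-hydroxy-N-methoxy-N,2,6,6-tetramethylcyclohexane-1-carboxamide | CON(C)C(=O)[C@H]1[C@H](C)[C@@H](O)CCC1(C)C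
F5 | step 10 | (1S,2S,3S)-3-hydroxy-2,6,6-trimethylcyclohexane-1-carbaldehyde | O=C[C@H]1[C@H](C)[C@@H](O)CCC1(C)C
F6 | step 12 | methyl (5R,6E)-5-hydroxy-3,3-dimethyloct-6-enoate | C/C=C/[C@H](O)CC(C)(C)CC(=O)OC
F7 | step 12 | (6R)-4,4-dimethyl-6-[(1E)-prop-1-en-1-yl]oxan-2-one | C/C=C/[C@H]1CC(C)(C)CC(=O)O1
F8 | step 12 | trimethyl({(2R)-4,4-dimethyl-2-[(1E)-prop-1-en-1-yl]-3,4-dihydro-2H-pyran-6-yl}oxy)silane | C/C=C/[C@H]1CC(C)(C)C=C(O[Si](C)(C)C)O1
F9 | step 12 | trimethylsilyl (1R,2R)-2,6,6-trimethylcyclohex-3-ene-1-carboxylate | C[Si](C)(C)OC(=O)[C@@H]1[C@H](C)C=CCC1(C)C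
F10 | step 12 | (1R,2R)-2,6,6-trimethylcyclohex-3-ene-1-carboxylic acid | OC(=O)[C@@H]1[C@H](C)C=CCC1(C)C
F11 | step 12 | (1R,4S,5S,8S)-4-iodo-2,2,8-trimethyl-6-oxabicyclo[3.2.1]octan-7-one | C[C@H]1[C@H]2C(=O)O[C@@H]1[C@@H](I)CC2(C)C
F12 | step 12 | (1R,5R,8S)-2,2,8-trimethyl-6-oxabicyclo[3.2.1]octan-7-one | C[C@H]1[C@H]2C(=O)O[C@@H]1CCC2(C)C
F13 | step 12 | methyl (1R,2S,3R)-3-hydroxy-2,6,6-trimethylcyclohexane-1-carboxylate | COC(=O)[C@@H]1[C@H](C)[C@H](O)CCC1(C)C
F14 | step 12 | methyl (1S,2S,3R)-3-hydroxy-2,6,6-trimethylcyclohexane-1-carboxylate | COC(=O)[C@H]1[C@H](C)[C@H](O)CCC1(C)C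
F15 | step 12 | (1S,2S,3R)-3-hydroxy-2,6,6-trimethylcyclohexane-1-carbaldehyde | O=C[C@H]1[C@H](C)[C@H](O)CCC1(C)C
F16 | step 12 | ethyl (2E,4E)-5-[(1S,2S,3R)-3-hydroxy-2,6,6-trimethylcyclohexyl]-3-methylpenta-2,4-dienoate | CCOC(=O)/C=C(C)/C=C/[C@H]1[C@H](C)[C@H](O)CCC1(C)C
F17 | step 13 | ethyl (2E,4E)-3-methyl-5-[(1S,2S,3S)-2,6,6-trimethyl-3-(4-nitrobenzoyloxy)cyclohexyl]penta-2,4-dienoate | CCOC(=O)/C=C(C)/C=C/[C@H]1[C@H](C)[C@@H](OC(=O)c2ccc(cc2)[N+](=O)[O-])CCC1(C)C
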